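(The numbers in the tables were computed with constants of no real substance, noise included.)

Reckon the mean age of the product in each flask, and read the share of J from that age.

| flask | G | X | D | remark | time |
|---|---|---|---|---|---|
| noon | 0.20 M | 0.18 M (fed, over 5.0 h) | 4.4 mM | run made earlier |  |
| dusk | 0.20 M | 0.61 M (fed, over 5.0 h) | 4.4 mM | run made earlier |  |
| larch | 0.20 M | 0.500 M (fed, over 5.0 h) | 4.4 mM |  | 6.0 h |
| alder | 0.20 M | 0.150 M | 4.4 mM | everything together at the start | 6.0 h |

| run | time / h | J / % | E / % |
|---|---|---|---|
| noon | 0.833 | 3 | 0 |
| noon | 1.50 | 6 | 1 |
| noon | 2.50 | 21 | 7 |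
| noon | 3.00 | 23 | 15 |
| noon | 4.00 | 28 | 16 |
| noon | 5.00 | 35 | 22 |
| noon | 6.00 | 31 | 29 |
| dusk | 0.500 | 4 | 0 |
| dusk | 0.667 | 7 | 4 |
| dusk | 1.00 | 14 | 6 |
| dusk | 1.50 | 24 | 10 |
| dusk | 2.50 | 41 | 24 |
| dusk | 4.00 | 47 | 41 |
| dusk | 6.00 | 43 | 46 |

(standard deviation of a reading: 2 percentage points)

- the earlier runs were read with a standard deviation of 2 percentage points
- a reading or a percentage of J counts all its forms, free or not

- the winner by share of J in all that became J or E; "neither" if no more than 2 percentage points parts them (larch / alder / neither)
- share of J in all that became J or E, larch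
- share of J in all that became J or E, alder

1. Call the share of J in J + E the selectivity s, and read it young in the dusk run at 1.50 h, where it stands at 70.6%; take this reading, with its scatter, as s0, the share at birth.

2. Read it old in the noon run at 6.00 h, where it stands at 51.7%, and since X went in evenly there over 5.0 h, take the mean age a, the time since the average portion of product was born, as half the feed time short of the reading time, 3.50 h.

3. Join the two ends with s = s0 exp(−κa), where κ is the fading rate of the share, 0.0892 /h; let s hang on age, since dusk took a charge of X larger than noon's by a factor of 3.39 and still ended at 48.3%.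

4. Solve the two extremes at 6.0 h: product born evenly over the feed gives 51.7%, and product born at the start, with a equal to the whole time, gives a floor of 41.3%.

5. Place larch, which is fed, between 48.3% and 51.7%. Place alder, which gets its X at the start, somewhat above the floor, taking its product as born early but not at one instant. The gap of 10 percentage points between the extremes exceeds the margin 2 points, so commit to larch.

6. Note that the forecast, which differs from this reckoning on alder, gave alder, with 50% for larch and 63% for alder, “matching noon at similar X dosed”.

7. Take the result: the winner is larch, with 50.8% for larch and 45.4% for alder.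

    G + X ⇌ J (K = 14.0 /M, k = 0.0710 /M/min)
    G + X ⇌ E (K = 34.0 /M, k = 0.0280 /M/min)
    J + D ⇌ E + D, rate k3*[D]*[J] forward; the back reaction follows from the equilibrium constant (k = 0.320 /M/min)
    D + J ⇌ Q (K = 9.10 /M, k = 0.440 /M/min)

8. See that in alder at 6.00 h free J is made more slowly than it is used up, at a ratio of 0.0190. Put κ back in: alder's share means a mean age of 4.96 h, and it stands above the floor. Read alder earlier, at 1.5 h: the floor there is 61.8%, and that flask shows 63.8%.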